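**Retrosynthetic overview**

1. Target 15 (ring numbering: C1 ketone, C2 propanoyl, C3 OH, C4 prenyl, C5 OH, C6 gem-diprenyl) is cut at C2–C3 and C4–C5. This gives a four-carbon piece (C5, C6, C1, C2 with the propanoyl group) and a two-carbon piece (C3, C4 with its prenyl group).
2. The four-carbon piece is carried as a temporary oxygen heterocycle, 6-ethyl-3,3-diprenylpyran-2,4-dione 7. Its O–C(=O) bond, absent from the target, ties the propanoyl oxygen to C5. The two-carbon piece is the enolate of thioester 12.
3. Enabling feature: the quaternary C6 between the C1 and C5 carbonyls cannot enolise. In ring 7 the C5 lactone carbonyl is therefore a vinylogous anhydride, and its leaving group is the enolate of the C1/propanoyl 1,3-diketone, which is the C2 nucleophile needed for the second bond.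
4. 7 comes from double C-prenylation of 6-ethyl-4-hydroxy-2-pyrone 3, itself from triacetic acid lactone 1; 12 comes from the Johnson–Claisen ester 11.
5. Ring order: the pyranone ring is bought with 1 and serves as the temporary ring; the only ring of the target, the carbocycle, is formed in step 6 as the pyranone is opened.

Key step: step 6

Assumption: the target is taken as the drawn enol tautomer of an achiral 2-acylcyclohexane-1,3,5-trione. It has no stereocentre and no stereogenic double bond, so no stereocontrol is required.

**Route**

Step 1
Reactants: 1 4-hydroxy-6-methyl-2H-pyran-2-one (triacetic acid lactone)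
Product: 3 6-ethyl-4-hydroxy-2H-pyran-2-one, via pyrone dianion dilithium salt 2 (not isolated)
Conditions: LiN(iPr)2 (2.2 equiv), THF, −78 °C; MeI (1.0 equiv), −78 → 0 °C; aq. HCl
Reagents that add atoms: iodomethane, CI
Why: The dianion (4-oxido group plus the vinylogous enolate from deprotonation of the 6-methyl group) should react with one equivalent of MeI at its more basic lateral carbon, a known gamma-alkylation of the triacetic acid lactone dianion.

Step 2
Reactants: 4 3-methylbut-2-en-1-ol (prenol)
Product: 5 methyl 3-methylbut-2-en-1-yl carbonate
Conditions: ClCO2Me (1.2 equiv), pyridine, CH2Cl2, 0 °C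
Reagents that add atoms: methyl chloroformate, COC(=O)Cl
Why: Acylation of the primary allylic alcohol by the chloroformate should give the mixed carbonate without allylic transposition.

Step 3
Reactants: 3 6-ethyl-4-hydroxy-2H-pyran-2-one; 5 methyl 3-methylbut-2-en-1-yl carbonate (2.1 equiv)
Product: 7 6-ethyl-3,3-bis(3-methylbut-2-en-1-yl)-2H-pyran-2,4(3H)-dione, via mono-prenyl pyrone 6 (not isolated)
Conditions: Pd(PPh3)4 (5 mol %), THF, 25 → 50 °C, exclusion of moisture
Reagents that add atoms: none
Why: Base-free Tsuji–Trost allylic alkylation: ionisation and decarboxylation of 5 give a π-prenyl palladium methoxide that deprotonates the strongly acidic pyrone, the soft C3 carbanion attacks the unsubstituted allyl terminus to give linear prenyl groups, any O-prenyl ether re-ionises under the zerovalent palladium catalyst and is funnelled to carbon, and the second alkylation at C3 sets the quaternary centre.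

Step 4
Reactants: 8 2-methylbut-3-en-2-ol; 9 triethyl orthoacetate
Product: 11 ethyl 5-methylhex-4-enoate, via mixed ketene acetal 10 (not isolated)
Conditions: EtCO2H (cat.), neat, 140 °C, EtOH distilled off
Reagents that add atoms: none
Why: Johnson–Claisen orthoester rearrangement: acid-catalysed exchange and loss of ethanol give ketene acetal 10, whose [3,3]-sigmatropic shift forms the new C–C bond at the vinyl terminus and leaves a trisubstituted alkene with two identical methyl groups, so no geometry needs control.

Step 5
Reactants: 11 ethyl 5-methylhex-4-enoate
Product: 12 S-phenyl 5-methylhex-4-enethioate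
Conditions: PhSH (1.5 equiv), AlMe3 (1.5 equiv), CH2Cl2, 0 → 25 °C, argon; aq. HCl
Reagents that add atoms: thiophenol, Sc1ccccc1
Why: Dimethylaluminium benzenethiolate, formed from AlMe3 and PhSH, should activate the ester carbonyl and deliver the thiolate (aluminium thiolate ester-to-thioester exchange), the strong Al–O bond driving the replacement of ethoxide.

Step 6
Reactants: 7 6-ethyl-3,3-bis(3-methylbut-2-en-1-yl)-2H-pyran-2,4(3H)-dione; 12 S-phenyl 5-methylhex-4-enethioate
Product: 15 postlupulone (3,5-dihydroxy-4,6,6-tris(3-methylbut-2-en-1-yl)-2-propanoylcyclohexa-2,4-dien-1-one), via lithium thioester enolate 13 (not isolated), via open-chain triketo thioester 14 (not isolated)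
Conditions: 12 (2.0 equiv), LiN(SiMe3)2 (2.0 equiv), THF, −78 °C; 7 (1.0 equiv), −78 → −20 °C; AcOH (1.0 equiv), −20 → 25 °C; aq. HCl
Reagents that add atoms: none
Why: Proposed new method: the hard lithium enolate 13 should add to the lactone carbonyl of 7, whose tetrahedral adduct collapses irreversibly because the ring oxygen leaves as the stabilised enolate of a 1,3-diketone (a Claisen acylation by a vinylogous anhydride); this forms the C4–C5 bond of the target and in the same event unmasks C2 as a nucleophile. Because the new beta-keto thioester is acidic, the second equivalent of 13 is consumed as a base, and one equivalent of AcOH then returns the monoanion of 14, in which the diketone carbon C2 acylates on the S-phenyl thioester, directly or after E1cB loss of thiophenolate to an acylketene, to form the C2–C3 bond and close the carbocycle in a 6-exo-trig Claisen (Dieckmann-type) mode. The closest known reaction types are the opening of enol lactones by carbanions with recyclisation (Fujimoto–Belleau annulation), the acylation of thioester enolates by activated acyl donors, and the base-mediated Claisen cyclisation of 3,5-diketo esters and thioesters to acylphloroglucinols and acyltetramic acids (Lacey–Dieckmann); the tandem use of a 3,3-dialkylpyran-2,4-dione as both acyl donor and latent nucleophile is the new element. No stereocentre is set: the target is achiral and the racemic thioester alpha-carbon of 14 ends as the enol carbon C4. The step needs site selectivity for the lactone carbonyl over the ring ketone and the enone beta-carbon, which kinetic addition of a lithium enolate at −78 °C should secure (ketone addition is reversible and the beta-carbon is doubly substituted), and C- over O-acylation in the closure, which should follow because O-acylation gives an enol lactone that thiophenolate reopens while the trione anion is the thermodynamic sink.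

**Compound list**

1 | 4-hydroxy-6-methyl-2H-pyran-2-one (triacetic acid lactone) | CC1=CC(O)=CC(=O)O1 | starting material
2 | dilithium salt of the dianion of 1 (4-oxido group and 6-CH2 carbanion) | [Li+].[Li+].[CH2-]C1=CC([O-])=CC(=O)O1 | intermediate (not isolated)
3 | 6-ethyl-4-hydroxy-2H-pyran-2-one | CCC1=CC(O)=CC(=O)O1 | intermediate
4 | 3-methylbut-2-en-1-ol (prenol) | CC(C)=CCO | starting material
5 | methyl 3-methylbut-2-en-1-yl carbonate | COC(=O)OCC=C(C)C | intermediate
6 | 6-ethyl-4-hydroxy-3-(3-methylbut-2-en-1-yl)-2H-pyran-2-one | CCC1=CC(O)=C(CC=C(C)C)C(=O)O1 | intermediate (not isolated)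
7 | 6-ethyl-3,3-bis(3-methylbut-2-en-1-yl)-2H-pyran-2,4(3H)-dione | CCC1=CC(=O)C(CC=C(C)C)(CC=C(C)C)C(=O)O1 | intermediate
8 | 2-methylbut-3-en-2-ol | CC(C)(O)C=C | starting material
9 | triethyl orthoacetate (1,1,1-triethoxyethane) | CCOC(C)(OCC)OCC | starting material
10 | 1-ethoxy-1-[(2-methylbut-3-en-2-yl)oxy]ethene (mixed ketene acetal) | C=C(OCC)OC(C)(C)C=C | intermediate (not isolated)
11 | ethyl 5-methylhex-4-enoate | CCOC(=O)CCC=C(C)C | intermediate
12 | S-phenyl 5-methylhex-4-enethioate | CC(C)=CCCC(=O)Sc1ccccc1 | intermediate
13 | lithium enolate of 12 (enolate geometry not controlled and of no consequence) | [Li+].CC(C)=CCC=C([O-])Sc1ccccc1 | intermediate (not isolated)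
14 | S-phenyl 2,4,4-tris(3-methylbut-2-en-1-yl)-3,5,7-trioxononanethioate (racemic at C2; present as its lithium enolates, drawn in the neutral triketo form) | CCC(=O)CC(=O)C(CC=C(C)C)(CC=C(C)C)C(=O)C(CC=C(C)C)C(=O)Sc1ccccc1 | intermediate (not isolated)
15 | postlupulone, 3,5-dihydroxy-4,6,6-tris(3-methylbut-2-en-1-yl)-2-propanoylcyclohexa-2,4-dien-1-one (achiral) | CCC(=O)C1=C(O)C(CC=C(C)C)=C(O)C(CC=C(C)C)(CC=C(C)C)C1=O | target

**Step count and risks**

Total step count: 6. Longest linear sequence: 3 steps (step 1, step 3, step 6; the branches through steps 2 and 4–5 are no longer).

Steps most likely to fail: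

1. Step 6 (proposed new method). The enolate may add in conjugate fashion to the enone carbon of 7 with ring opening to a carboxylate, or act as a base toward the 6-ethyl group. The open-chain intermediate may also stall, or close through oxygen or by aldol addition to the propanoyl carbonyl instead of by C-acylation. The fallback uses known chemistry, sets out from 1 and rejoins the route at 15. The dianion 2 is C-acylated at its lateral carbon with methyl propanoate (a third equivalent of LiN(iPr)2, THF, −78 → 0 °C) to give 4-hydroxy-6-(2-oxobutyl)-2H-pyran-2-one F1. Mg(OMe)2 in MeOH at reflux should open the pyranone and reclose the triketo acid derivative in the Claisen mode to 1-(2,4,6-trihydroxyphenyl)propan-1-one F2. Dearomatising triple C-prenylation of F2 with commercial 1-bromo-3-methylbut-2-ene (3.2 equiv) and NaOMe in MeOH at 0 °C, a known type of C-alkylation of acylphloroglucinols, should then give 15 after separation from less and O-prenylated material.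

2. Step 3. The nucleophile may attack the substituted terminus of the π-allyl ligand (reverse-prenyl groups), the reaction may stop after the first alkylation or at O-prenyl ethers, and the moisture- and alkoxide-sensitive product may be opened by the methoxide left once the acidic pronucleophile is used up. The fallback sets out from 3 and rejoins at 7. It replaces π-allyl chemistry by direct SN2 alkylation with commercial 1-bromo-3-methylbut-2-ene (2.2 equiv), K2CO3, dry acetone, 56 °C. This can deliver only linear prenyl groups, passes through 6, and should give 7 beside separable O-prenyl ethers; it makes no new compound.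

3. Step 1. The dianion may be alkylated twice at the lateral carbon, or at C3 or oxygen, and it is poorly soluble. The fallback sets out from 1 and rejoins at 3. It removes the acidic hydroxyl before metalation: O-methylation (Me2SO4, K2CO3, acetone, 56 °C) gives 4-methoxy-6-methyl-2H-pyran-2-one F3. Lateral lithiation and methylation (LiN(iPr)2, THF, −78 °C; MeI) give 6-ethyl-4-methoxy-2H-pyran-2-one F4. SN2 demethylation of the vinylogous methyl ester (LiI, pyridine, reflux; aq. HCl) returns 3.

**Further compounds**

F1 | step 6 | 4-hydroxy-6-(2-oxobutyl)-2H-pyran-2-one | CCC(=O)CC1=CC(O)=CC(=O)O1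
F2 | step 6 | 1-(2,4,6-trihydroxyphenyl)propan-1-one | CCC(=O)c1c(O)cc(O)cc1O
F0 | step 3 | none | none
F3 | step 1 | 4-methoxy-6-methyl-2H-pyran-2-one | COC1=CC(=O)OC(C)=C1
F4 | step 1 | 6-ethyl-4-methoxy-2H-pyran-2-one | CCC1=CC(OC)=CC(=O)O1
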